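**Retrosynthetic overview**
1. Pakyonol ⇐ hydrogenation (C=C saturation and O-debenzylation) ⇐ 20-membered stilbene ⇐ McMurry ring closure of an open-chain dialdehyde. The CH2–CH2 bridge between the para-phenylene ring B and the hydroxylated ring C is cut between its two benzylic carbons, and both are carried as formyl carbons (like polarity).
2. Enabling feature: on ring B and on ring C the bridge carbon sits para to the diaryl ether oxygen (ring C: bridge at C1, O-aryl at C4, OH at C3). Each formyl group therefore first activates the SNAr that builds its own diaryl ether (A–O–B and C–O–D) and is then joined to its twin.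
3. The other bridge (ring A carbon para to OMe –CH2CH2– ring D, meta to both ether oxygens) ⇐ Heck coupling of an A–B aryl bromide with a C–D styrene, then chemoselective alkene hydrogenation.
4. Ring order: the four benzene rings are bought; the only ring made is the 20-membered macrocycle (3 atoms of A, O, 4 of B, CH2CH2, 4 of C, O, 3 of D, CH2CH2), closed last.

Key step: step 6

Assumption: the target has no stereocentre; the alkene geometries on the way (E after the Heck step, Z expected after ring closure) are erased by hydrogenation, and the macrocyclic alkene is drawn as the Z isomer that the ring should favour.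

Step 1
Reactants: 1 5-bromo-2-methoxyphenol; 2 4-fluorobenzaldehyde
Product: 3 4-(5-bromo-2-methoxyphenoxy)benzaldehyde
Conditions: K2CO3, DMF, 130 °C
Reagents that add atoms: none
Why: SNAr, in which the phenoxide of 1 displaces the fluoride para to the formyl group of 2 through a Meisenheimer adduct, while the unactivated aryl bromide stays inert.

Step 2
Reactants: 4 4-fluoro-3-hydroxybenzaldehyde
Product: 5 3-(benzyloxy)-4-fluorobenzaldehyde
Conditions: BnBr, K2CO3, DMF, rt
Reagents that add atoms: benzyl bromide, BrCc1ccccc1
Why: Williamson ether synthesis (SN2 of the phenoxide on benzyl bromide); the benzyl ether keeps the ortho oxygen from deactivating the fluoride as a phenoxide in step 3 and leaves in the final hydrogenation.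

Step 3
Reactants: 6 3-ethenylphenol (3-vinylphenol); 5 3-(benzyloxy)-4-fluorobenzaldehyde
Product: 7 3-(benzyloxy)-4-(3-ethenylphenoxy)benzaldehyde
Conditions: Cs2CO3, BHT (cat.), DMSO, 90 °C
Reagents that add atoms: none
Why: SNAr, in which the phenoxide of 6 displaces the fluoride of 5 that is para to the formyl group; moderate temperature and a radical inhibitor should keep the styrene from polymerising.

Step 4
Reactants: 3 4-(5-bromo-2-methoxyphenoxy)benzaldehyde; 7 3-(benzyloxy)-4-(3-ethenylphenoxy)benzaldehyde
Product: 8 3-(benzyloxy)-4-[3-[(E)-2-[3-(4-formylphenoxy)-4-methoxyphenyl]ethenyl]phenoxy]benzaldehyde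
Conditions: Pd(OAc)2 (2 mol %), P(o-tol)3 (4 mol %), NaOAc, DMA, 120 °C
Reagents that add atoms: none
Why: Mizoroki–Heck reaction, in which oxidative addition of Pd(0) into the aryl bromide, syn insertion of the styrene at its terminal carbon and syn β-hydride elimination should give the E-stilbene; aldehydes and the benzyl ether are inert.

Step 5
Reactants: 8 the (E)-stilbene dialdehyde
Product: 9 3-(benzyloxy)-4-[3-[2-[3-(4-formylphenoxy)-4-methoxyphenyl]ethyl]phenoxy]benzaldehyde (seco-dialdehyde)
Conditions: H2 (1 atm), 10% Pd/C, Ph2S (0.01 equiv), EtOAc, rt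
Reagents that add atoms: none
Why: Chemoselective catalytic hydrogenation on sulfur-poisoned Pd/C, where diphenyl sulfide lowers the catalyst activity so that the stilbene C=C is saturated while aryl aldehydes and the aryl benzyl ether should remain untouched.

Step 6
Reactants: 9 the seco-dialdehyde
Product: 11 O-benzyl-dehydropakyonol (20-membered macrocycle with a Z-CH=CH bridge between rings B and C), via titanium pinacolate 10 (not isolated)
Conditions: TiCl4 (12 equiv), Zn (24 equiv), pyridine, THF, reflux; 9 added by syringe pump over 24 h (final c ≈ 2 mM)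
Reagents that add atoms: none
Why: McMurry coupling: low-valent titanium transfers one electron to each aryl aldehyde, the two titanium-bound ketyl radicals (both formerly electrophilic carbons) couple to the cyclic pinacolate 10, and at reflux titanium deoxygenates the diolate to the alkene, driven by Ti–O bond formation. The closest known reaction type is the intramolecular McMurry macrocyclisation of aryl dialdehydes used for stilbene-bridged cyclophanes and macrocyclic bis(bibenzyl) ethers. The 20-membered ring closes end to end between the two trigonal formyl carbons, an exo-type macrocyclisation free of Baldwin constraints and helped by both ketyls being held on titanium. No stereocentre results, because the two carbinol centres of 10 are destroyed in the same flask and the alkene geometry is erased in step 7. The step needs intramolecular over intermolecular coupling, which slow addition into excess reagent and the kinked substrate (meta-linked rings A and D, a flexible CH2CH2 hinge and two ether hinges) should secure; chemoselectivity follows because the aldehydes are the only reducible groups beside the inert benzyl and methyl ethers.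

Step 7
Reactants: 11 O-benzyl-dehydropakyonol
Product: 13 pakyonol, via O-benzylpakyonol 12 (not isolated)
Conditions: H2 (1 atm), 10% Pd/C, EtOAc/EtOH, rt
Reagents that add atoms: none
Why: Heterogeneous hydrogenation and hydrogenolysis on unpoisoned Pd/C, in which the cis-stilbene should be saturated first (12) and the aryl benzyl ether then cleaved to the free phenol; diaryl ethers and the methyl ether are stable.

**Compound list**
1 | 5-bromo-2-methoxyphenol | COc1ccc(Br)cc1O | starting material
2 | 4-fluorobenzaldehyde | O=Cc1ccc(F)cc1 | starting material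
3 | 4-(5-bromo-2-methoxyphenoxy)benzaldehyde | COc1ccc(Br)cc1Oc1ccc(C=O)cc1 | intermediate
4 | 4-fluoro-3-hydroxybenzaldehyde | O=Cc1ccc(F)c(O)c1 | starting material
5 | 3-(benzyloxy)-4-fluorobenzaldehyde | O=Cc1ccc(F)c(OCc2ccccc2)c1 | intermediate
6 | 3-ethenylphenol (3-vinylphenol) | C=Cc1cccc(O)c1 | starting material
7 | 3-(benzyloxy)-4-(3-ethenylphenoxy)benzaldehyde | C=Cc1cccc(Oc2ccc(C=O)cc2OCc2ccccc2)c1 | intermediate
8 | 3-(benzyloxy)-4-[3-[(E)-2-[3-(4-formylphenoxy)-4-methoxyphenyl]ethenyl]phenoxy]benzaldehyde | COc1ccc(/C=C/c2cccc(Oc3ccc(C=O)cc3OCc3ccccc3)c2)cc1Oc1ccc(C=O)cc1 | intermediate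
9 | 3-(benzyloxy)-4-[3-[2-[3-(4-formylphenoxy)-4-methoxyphenyl]ethyl]phenoxy]benzaldehyde (seco-dialdehyde) | COc1ccc(CCc2cccc(Oc3ccc(C=O)cc3OCc3ccccc3)c2)cc1Oc1ccc(C=O)cc1 | intermediate
10 | titanium pinacolate of the macrocycle (cyclic 1,2-diolate on titanium between rings B and C; drawn as the free 1,2-diol; configuration not defined, both carbinol centres are destroyed in the same flask) | COc1ccc2cc1Oc1ccc(cc1)C(O)C(O)c1ccc(c(OCc3ccccc3)c1)Oc1cccc(c1)CC2 | intermediate
11 | O-benzyl-dehydropakyonol (20-membered macrocycle, Z-CH=CH bridge between rings B and C, OBn on ring C) | COc1ccc2cc1Oc1ccc(cc1)/C=C\c1ccc(c(OCc3ccccc3)c1)Oc1cccc(c1)CC2 | intermediate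
12 | O-benzylpakyonol | COc1ccc2cc1Oc1ccc(cc1)CCc1ccc(c(OCc3ccccc3)c1)Oc1cccc(c1)CC2 | intermediate
13 | pakyonol | COc1ccc2cc1Oc1ccc(cc1)CCc1ccc(c(O)c1)Oc1cccc(c1)CC2 | target

**Step count and risks**

Total step count: 7. Longest linear sequence: 6 steps (steps 2–7, from 4).

Steps most likely to fail:

Step 6 (ring closure). Intermolecular ketyl coupling may outrun cyclisation and give oligomers, or deoxygenation may stall at the pinacol stage. The fallback closes the ring by two SN2 reactions at sulfur and contracts it afterwards. It sets out from 9. NaBH4 (MeOH/THF, 0 °C) should give the seco-diol F1, and PBr3 (CH2Cl2, 0 °C) the bis(benzyl bromide) F2. Slow simultaneous addition of F2 and Na2S·9H2O to EtOH/THF under high dilution should give the 21-membered cyclic sulfide F3. mCPBA (2.2 equiv, CH2Cl2, 0 °C) should give the cyclic sulfone F4. A Ramberg–Bäcklund reaction (CBr2F2, KOH on alumina, t-BuOH/CH2Cl2) should then extrude SO2 and come back to the route at 11, which step 7 converts to 13.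

Step 5 (chemoselective hydrogenation). The formyl groups may be over-reduced or the benzyl ether lost before the alkene is fully saturated. The fallback masks the aldehydes and reduces the alkene with diimide instead of hydrogen on a metal. It sets out from 8. Ethylene glycol, p-TsOH (cat.), toluene, Dean–Stark should give the stilbene bis(1,3-dioxolane) F5. Diimide from TsNHNH2/NaOAc (DME/H2O, reflux) should saturate the alkene to the bibenzyl bis(1,3-dioxolane) F6 without touching the benzyl ether. 1 M HCl/THF (rt) should release the aldehydes and come back to the route at 9.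

Step 3 (SNAr with the vinylphenol). The styrene may polymerise under hot basic conditions before the hindered fluoride, ortho to OBn, is displaced. The fallback installs the vinyl group after the ether. It sets out from 5. 3-Bromophenol, K2CO3, DMF, 120 °C should give 3-(benzyloxy)-4-(3-bromophenoxy)benzaldehyde F7. Suzuki–Miyaura vinylation with potassium vinyltrifluoroborate (PdCl2(dppf), Cs2CO3, THF/H2O, 70 °C) should come back to the route at 7.

**Further compounds**
F1 | step 6 | seco-diol: [3-(benzyloxy)-4-[3-[2-[3-[4-(hydroxymethyl)phenoxy]-4-methoxyphenyl]ethyl]phenoxy]phenyl]methanol | COc1ccc(CCc2cccc(Oc3ccc(CO)cc3OCc3ccccc3)c2)cc1Oc1ccc(CO)cc1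
F2 | step 6 | bis(benzyl bromide) corresponding to F1 | COc1ccc(CCc2cccc(Oc3ccc(CBr)cc3OCc3ccccc3)c2)cc1Oc1ccc(CBr)cc1
F3 | step 6 | 21-membered cyclic sulfide (CH2–S–CH2 between rings B and C, OBn on ring C) | COc1ccc2cc1Oc1ccc(cc1)CSCc1ccc(c(OCc3ccccc3)c1)Oc1cccc(c1)CC2
F4 | step 6 | 21-membered cyclic sulfone (CH2–SO2–CH2 between rings B and C, OBn on ring C) | COc1ccc2cc1Oc1ccc(cc1)CS(=O)(=O)Cc1ccc(c(OCc3ccccc3)c1)Oc1cccc(c1)CC2
F5 | step 5 | bis(1,3-dioxolane) of (E)-stilbene dialdehyde 8 | COc1ccc(/C=C/c2cccc(Oc3ccc(C4OCCO4)cc3OCc3ccccc3)c2)cc1Oc1ccc(C2OCCO2)cc1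
F6 | step 5 | bis(1,3-dioxolane) of seco-dialdehyde 9 | COc1ccc(CCc2cccc(Oc3ccc(C4OCCO4)cc3OCc3ccccc3)c2)cc1Oc1ccc(C2OCCO2)cc1
F7 | step 3 | 3-(benzyloxy)-4-(3-bromophenoxy)benzaldehyde | O=Cc1ccc(Oc2cccc(Br)c2)c(OCc2ccccc2)c1
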